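(Readings and results were computed for substances that don't exist; scatter was added.)

The reading at 40 h lies twice as far out as our last reading at 20.0 h, so we must reckon what happens to target after the runs stop.

| flask | starting material | partner | second substrate | remark | time |
|---|---|---|---|---|---|
| green | 0.63 M | 0.75 M | 0.50 M | run made earlier |  |
| grey | 1.8 M | 0.75 M | 0.50 M | run made earlier |  |
| birch | 1.5 M | 0.750 M | 0.500 M |  | 40 h |
| elm | 0.50 M | 0.750 M | 0.500 M |  | 40 h |

| run | time / h | target / % | starting material / % |
|---|---|---|---|
| green | 1.33 | 13 | 82 |
| green | 4.00 | 24 | 67 |
| green | 8.00 | 34 | 51 |
| green | 10.0 | 32 | 44 |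
| green | 15.0 | 33 | 39 |
| green | 20.0 | 34 | 31 |
| grey | 1.50 | 12 | 85 |
| grey | 2.50 | 12 | 77 |
| grey | 4.00 | 19 | 69 |
| grey | 8.00 | 14 | 54 |
| grey | 12.0 | 14 | 56 |
| grey | 20.0 | 10 | 41 |

(each reading ± 2 percentage points)

- the flask that ends with the higher amount of target, in percent of the starting material charged, or "neither" when 2 percentage points or less lies between them (birch / elm / neither)
- final target, as a percentage of the starting material charged, in birch
- final target, as a percentage of the starting material charged, in elm



- **Time.** By hand, a stable target would stay at its last reading. Green reads that way, with 34% at 8.00 h and 34% at 20.0 h, but grey goes from 14% to 10% over the same stretch.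
- **Charge.** Suppose starting material eats target, a pseudo-first-order loss at a rate proportional to the charge times the fraction f of it left. Integrated, the logarithm of target then falls in proportion to a dose: charge times mean f times hours.
- Grey's dose from 8.00 h to 20.0 h is 616 M·min, and its fall gives 0.0328 M⁻¹ h⁻¹, our erosion constant: the logarithmic loss of target per unit of dose. With readings good to 2 percentage points, it is rough.
- **Our reckoning.** Partner and second substrate are charged alike in green, grey, birch and elm, so the settings we turn are the time and the charge of starting material. We start each flask from the nearest run's last reading, a crude step, and hold f there for the last stretch.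
- Elm's dose of 186 M·min is smaller than birch's 738 M·min. By this estimate elm ends near 30.7% and birch near 6.68%.
- **The forecast.** It names elm, with birch 9% and elm 29%: “That points to target being consumed in a step dependent on starting material”. Our birch is lower and our elm higher, but the order is the same.
- **The result.** The flasks give elm, with birch 6.93% and elm 29.4%.

    target ⇌ isomer of the product (K = 0.127, k = 0.229 h⁻¹)
    second substrate + partner ⇌ second product (K = 2.01 M⁻¹, k = 0.0318 M⁻¹ h⁻¹)
    starting material + target → side product (k = 0.0922 M⁻¹ h⁻¹)
    starting material + partner ⇌ target (K = 3.60 M⁻¹, k = 0.175 M⁻¹ h⁻¹)

- Applied to the second half of elm, the erosion constant takes target from 37.3% to 34.1%, above the 29.4% elm reaches. Applied to elm read at 6.0 d, it gives 21.9% against the 12.8% elm holds then, so elm loses more target than the constant read from grey reckons. The erosion itself is proven on birch: without the path from starting material + target to side product, birch ends at 31.9% instead of 6.93%.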